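**Remarks on the chemistry.** Unit 1 is the flavone bonded through C2 to the central anisole ring (atoms O1, C2–C8a; rings A1 and C1; central ring B1 = C1'–C6'). Unit 2 is the flavone bonded through C8'' (atoms O1'', C2''–C8a''; rings A2 and C2; its 4-methoxyphenyl ring B2 = C1'''–C6'''). The SMILES gives no descriptor for the C2'–C8'' axis; the route does not control it and should deliver the compound as drawn (the racemate, if the axis is configurationally stable). Compounds 1, 3 and 8 are taken to be commercial.

## Analysis of the target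

The target is a 2',8''-linked biflavone. Unit 1 is a 5,7-dihydroxyflavone whose ring B1 carries a methoxy group at C4' and, at C2', the C8'' carbon of unit 2. Unit 2 is a 5''-hydroxy-7''-methoxyflavone with a 4-methoxyphenyl ring B2. There is no stereogenic centre; the only stereochemical element is the C2'–C8'' axis, which has three ortho substituents (C1' with ring C1, C7''–OMe and C8a''–O1''). The sensitive groups are two chelated peri hydroxyls (C5–OH, C5''–OH), one free acidic phenol (C7–OH), three aryl methyl ethers that must survive the end game, and two γ-pyranones that open with hydroxide or hard carbon nucleophiles. The difficulties are the hindered biaryl bond, the unsymmetrical linkage (one flavone joined through its B ring, the other through C8), and the oxygen pattern: of six phenolic oxygens three are methylated, and both free hydroxyls of ring A1 sit on one ring. The feature that the plan exploits is ring A1. Its oxygens at C5, C7 and C8a are mutually meta, and C4a, which carries the C4 carbonyl, lies between C5–O and C8a–O1. This is the polarity pattern of an aryne C4a≡C8a with an alkoxy group on C5 beside the triple bond: an oxygen nucleophile is directed to C8a and the acyl carbon C4 to C4a.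

## Retrosynthetic reasoning

Target 20 is traced back to 18, in which the two ring A1 hydroxyls are benzyl ethers and O5'' is a methyl ether. All three groups fall to one chelating Lewis acid, while the non-chelated methyl ethers on C4', C7'' and C4''' stay. O5'' must be capped up to that point, because a free phenol would be arylated in the key step.

Compound 18 is cut in ring C1 at O1–C8a and at C4–C4a, with O1–C2 closed in the same operation. This removes the whole of ring A1 as aryne 16 (from silyl triflate 15) and leaves propiolic acid 7, in which C2, C3, C4, O1 and the carbonyl oxygen are already in place. The cut is made here because ring A1 is the one ring whose substitution pattern an aryne can deliver with full regiocontrol, and because unit 2 and the hindered biaryl bond pass through untouched. The forward reaction must add the carboxylate oxygen to C8a, shift the acyl group to C4a and close the pyranone in the 6-endo mode.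

Acid 7 is traced to terminal alkyne 5 by removal of the carboxyl carbon (the future C4), and 5 to aldehyde 4 by removal of the alkyne terminus (the future C3). Both are one-carbon extensions under mild carbonate conditions that the pyranone of unit 2 tolerates.

Aldehyde 4 is cut at the biaryl bond C2'–C8'' into iodide 2 and boronic acid 3. The coupling is placed early, where one partner is a small benzaldehyde, and not late between two complete flavones.

Iodide 2 comes from 1 by electrophilic substitution at C8''. Compound 1 already holds rings A2, C2 and B2 with all three oxygens methylated, which is what steers the electrophile to C8''.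

Silyl triflate 15 is traced through silyl carbamate 13 and carbamate 9 to phenol 8. The silyl group is placed by directed ortho-metalation at the carbon between the carbamate and one benzyloxy group, so the aryne forms next to an ether oxygen.

## Alternatives that were turned down

Alternative 1: the textbook cut, at the biaryl bond C2'–C8'' as the last skeletal bond. A bromoflavone A1, 5,7-bis(benzyloxy)-2-(2-bromo-4-methoxyphenyl)-4H-chromen-4-one, would be built by a Baker–Venkataraman sequence and converted into its pinacol boronate A2. Suzuki–Miyaura coupling of A2 with iodide 2 would give 18. It was turned down because the coupling then joins two bulky flavones across three ortho substituents. In addition, the boron of A2 sits ortho to an electron-poor chromonyl group and is prone to protodeboronation. A1 costs a separate esterification, rearrangement, cyclodehydration and borylation sequence, so the route is longer and its risk lies in the last bond.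

Alternative 2: a polyketide-type folding that grows ring A2 on the benzylic carbon of a homophthalate, so that the biaryl bond is never coupled. The chain A3, methyl 6-[5-methoxy-2-(methoxycarbonyl)phenyl]-3,5-dioxohexanoate, would be folded by an intramolecular Claisen condensation of its benzylic carbon onto the terminal ester. This would give the arylphloroglucinol A4, methyl 4-methoxy-2-(2,4,6-trihydroxyphenyl)benzoate. It was turned down on three counts:
- 3,5-Dioxo esters close more readily at oxygen, to 4-hydroxy-2-pyranones, than at a benzylic carbon activated by a single carbonyl group.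
- A4 has two equivalent ortho hydroxyls and would lactonise onto the C1' ester to the benzochromenone A5, 1,3-dihydroxy-9-methoxy-6H-benzo[c]chromen-6-one. This uses up the carbon needed as C2 of ring C1.
- Nothing in A4 or A5 tells O1'' from O5'' and O7''. The later acylation, the closure to the 8-aryl and not the 6-aryl chromone, and the single methylation at O7'' would all be uncontrolled and would add many steps after the key step.

Alternative 3: construction of the central ring B1 by cycloaddition. The bis-flavone alkyne A6, 5,7-bis(benzyloxy)-2-{[5,7-dimethoxy-2-(4-methoxyphenyl)-4-oxo-4H-chromen-8-yl]ethynyl}-4H-chromen-4-one, would undergo Diels–Alder reaction with the diene A7, 2-methoxybuta-1,3-diene. This would give the cyclohexadiene A8, which would be dehydrogenated to 18. It was turned down for these reasons: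
- The alkyne of A6 is disubstituted and flanked by the ortho,ortho'-disubstituted ring A2, so it is a poor dienophile. It would need temperatures at which A7 polymerises.
- The regiochemistry (methoxy on C4', not C5') rests only on the weak polarisation by the vinylogous ester of ring C1.
- A6 needs a 2-ethynylchromone that takes several steps to make.
- The effort goes into ring B1, the cheapest ring of the molecule.

Key step: step 8

## Route

Step 1
Reactants: 1 5,7-dimethoxy-2-(4-methoxyphenyl)-4H-chromen-4-one
Product: 2 8-iodo-5,7-dimethoxy-2-(4-methoxyphenyl)-4H-chromen-4-one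
Conditions: NIS, CF3CO2H (cat.), MeCN, rt
Reagents that add atoms: N-iodosuccinimide, O=C1CCC(=O)N1I
Why: Electrophilic aromatic iodination; 5,7-dialkoxyflavones are substituted at C8'' (C6'' lies between two methoxy groups), whereas a free peri hydroxyl would steer to C6'', which is one reason O5'' is kept methylated.

Step 2
Reactants: 2 8-iodo-5,7-dimethoxy-2-(4-methoxyphenyl)-4H-chromen-4-one; 3 (2-formyl-5-methoxyphenyl)boronic acid
Product: 4 2-[5,7-dimethoxy-2-(4-methoxyphenyl)-4-oxo-4H-chromen-8-yl]-4-methoxybenzaldehyde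
Conditions: Pd(OAc)2 (5 mol%), SPhos (10 mol%), K3PO4, toluene/H2O, 90 °C
Reagents that add atoms: none
Why: Suzuki–Miyaura coupling forms C2'–C8''; the bulky, electron-rich dialkylbiarylphosphine on zerovalent palladium is the standard answer to a di-ortho-substituted aryl iodide, and the boron partner is small.

Step 3
Reactants: 4 2-[5,7-dimethoxy-2-(4-methoxyphenyl)-4-oxo-4H-chromen-8-yl]-4-methoxybenzaldehyde
Product: 5 8-(2-ethynyl-5-methoxyphenyl)-5,7-dimethoxy-2-(4-methoxyphenyl)-4H-chromen-4-one
Conditions: dimethyl (1-diazo-2-oxopropyl)phosphonate, K2CO3, MeOH/THF, 0 °C to rt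
Reagents that add atoms: dimethyl (1-diazo-2-oxopropyl)phosphonate, COP(=O)(OC)C(=[N+]=[N-])C(C)=O
Why: Seyferth–Gilbert homologation in the Ohira–Bestmann variant turns the aldehyde into the terminal alkyne; carbonate in methanol at room temperature should leave the fully O-methylated pyranone intact.

Step 4
Reactants: 5 8-(2-ethynyl-5-methoxyphenyl)-5,7-dimethoxy-2-(4-methoxyphenyl)-4H-chromen-4-one
Product: 7 3-{2-[5,7-dimethoxy-2-(4-methoxyphenyl)-4-oxo-4H-chromen-8-yl]-4-methoxyphenyl}prop-2-ynoic acid, via cesium arylpropiolate 6 (not isolated)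
Conditions: CO2 (2 atm), Cs2CO3, AgI (2 mol%), DMF, 50 °C; then 1 M HCl, 0 °C
Reagents that add atoms: carbon dioxide, O=C=O
Why: Direct C–H carboxylation of a terminal alkyne; the metal acetylide formed with carbonate takes up CO2, and the cesium propiolate is stable at 50 °C under CO2 pressure; substrate 5 has no other acidic hydrogen.

Step 5
Reactants: 8 3,5-bis(benzyloxy)phenol
Product: 9 3,5-bis(benzyloxy)phenyl N-isopropylcarbamate
Conditions: i-PrNCO, Et3N (cat.), CH2Cl2, rt
Reagents that add atoms: isopropyl isocyanate, CC(C)N=C=O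
Why: Base-catalysed addition of the phenol to the isocyanate installs a directing group that can later be removed under mild basic conditions.

Step 6
Reactants: 9 3,5-bis(benzyloxy)phenyl N-isopropylcarbamate
Product: 13 3,5-bis(benzyloxy)-2-(trimethylsilyl)phenyl N-isopropylcarbamate, via N-silyl carbamate 10 (not isolated), via aryllithium 11 (not isolated), via bis-silyl carbamate 12 (not isolated)
Conditions: TBSOTf, TMEDA, Et2O, 0 °C to rt; n-BuLi, TMEDA, −78 °C; TMSCl, −78 °C to rt; aq NaHSO4
Reagents that add atoms: chlorotrimethylsilane, C[Si](C)(C)Cl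
Why: Directed ortho-metalation; transient N-silylation blocks N–H deprotonation and isocyanate loss, and lithiation occurs at C2, which lies between the carbamate and a benzyloxy group (C2 and C6 are equivalent by symmetry); the N-silyl group falls off on acidic work-up.

Step 7
Reactants: 13 3,5-bis(benzyloxy)-2-(trimethylsilyl)phenyl N-isopropylcarbamate
Product: 15 3,5-bis(benzyloxy)-2-(trimethylsilyl)phenyl trifluoromethanesulfonate, via silylphenol 14 (not isolated)
Conditions: DBU, Et2NH, MeCN, 40 °C; then PhNTf2, rt
Reagents that add atoms: N-phenylbis(trifluoromethanesulfonimide), O=S(=O)(N(c1ccccc1)S(=O)(=O)C(F)(F)F)C(F)(F)F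
Why: E1cB cleavage of the N-monosubstituted carbamate, with the released isocyanate trapped by diethylamine, gives the phenoxide, which is triflated in the same flask to the ortho-silylaryl triflate.

Step 8
Reactants: 7 3-{2-[5,7-dimethoxy-2-(4-methoxyphenyl)-4-oxo-4H-chromen-8-yl]-4-methoxyphenyl}prop-2-ynoic acid; 15 3,5-bis(benzyloxy)-2-(trimethylsilyl)phenyl trifluoromethanesulfonate
Product: 18 5,7-bis(benzyloxy)-2-{2-[5,7-dimethoxy-2-(4-methoxyphenyl)-4-oxo-4H-chromen-8-yl]-4-methoxyphenyl}-4H-chromen-4-one, via aryne 16 (not isolated), via ynone phenoxide 17 (not isolated)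
Conditions: CsF (4 equiv), THF, 125 °C, sealed tube
Reagents that add atoms: none
Why: Fluoride unmasks 15 to aryne 16, whose C1≡C2 bond is polarised and distorted by the inductively withdrawing benzyloxy group on C3, so the cesium carboxylate of 7 should add through oxygen at C1 (the future C8a, meta to both ether oxygens) and leave the aryl anion on C2 (the future C4a). This anion sits next to the new ester carbonyl and attacks it through a four-membered alkoxide that opens by C–O scission, so the aryne has inserted into the C–O bond of the acid and C4–C4a is formed by anionic O-to-C acyl transfer, giving ynone phenoxide 17. The phenoxide then closes ring C1 by 6-endo-dig oxa-Michael addition to the ynone β-carbon (O1–C2), and the resulting vinyl anion takes up the proton that the acid had given to fluoride. The closest known reaction type is the insertion of arynes into the C–O bond of carboxylic acids to give o-hydroxyaryl ketones, which with 3-arylpropiolic acids is known to run on to flavones; the acyl shift is the same event as in aryne acyl-alkylation. No stereocentre is formed, and the C2'–C8'' axis is already present and is not touched. The step needs oxygen attack at C1 and not C2 (secured by the C3 benzyloxy group beside the triple bond, the remote C5 benzyloxy group being a much weaker director), acyl transfer in preference to protonation of the aryl anion (favoured by excess CsF, which keeps the acid as its carboxylate, and by the intramolecular shift at 125 °C), and 6-endo in preference to 5-exo closure (expected for attack on the soft β-carbon of an ynone whose carbonyl is flanked by an ortho alkoxy group). Compound 7 carries no O–H or N–H that an aryne could arylate.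

Step 9
Reactants: 18 5,7-bis(benzyloxy)-2-{2-[5,7-dimethoxy-2-(4-methoxyphenyl)-4-oxo-4H-chromen-8-yl]-4-methoxyphenyl}-4H-chromen-4-one
Product: 20 5,7-dihydroxy-2-{2-[5-hydroxy-7-methoxy-2-(4-methoxyphenyl)-4-oxo-4H-chromen-8-yl]-4-methoxyphenyl}-4H-chromen-4-one, via tris(dichloroboryl) ether 19 (not isolated)
Conditions: BCl3, C6HMe5, CH2Cl2, −78 °C to 0 °C; then MeOH/H2O
Reagents that add atoms: none
Why: BCl3 with pentamethylbenzene as benzyl cation scavenger cleaves aryl benzyl ethers at low temperature, and on warming it cleaves the peri C5''–OMe through chelation to the C4'' carbonyl; the non-chelated methyl ethers on C4', C7'' and C4''' should be inert at or below 0 °C.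

## Compound list

1 | 5,7-dimethoxy-2-(4-methoxyphenyl)-4H-chromen-4-one | COc1ccc(-c2cc(=O)c3c(OC)cc(OC)cc3o2)cc1 | starting material
2 | 8-iodo-5,7-dimethoxy-2-(4-methoxyphenyl)-4H-chromen-4-one | COc1ccc(-c2cc(=O)c3c(OC)cc(OC)c(I)c3o2)cc1 | intermediate
3 | (2-formyl-5-methoxyphenyl)boronic acid | COc1ccc(C=O)c(B(O)O)c1 | starting material
4 | 2-[5,7-dimethoxy-2-(4-methoxyphenyl)-4-oxo-4H-chromen-8-yl]-4-methoxybenzaldehyde | COc1ccc(-c2cc(=O)c3c(OC)cc(OC)c(-c4cc(OC)ccc4C=O)c3o2)cc1 | intermediate
5 | 8-(2-ethynyl-5-methoxyphenyl)-5,7-dimethoxy-2-(4-methoxyphenyl)-4H-chromen-4-one | COc1ccc(-c2cc(=O)c3c(OC)cc(OC)c(-c4cc(OC)ccc4C#C)c3o2)cc1 | intermediate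
6 | cesium 3-{2-[5,7-dimethoxy-2-(4-methoxyphenyl)-4-oxo-4H-chromen-8-yl]-4-methoxyphenyl}prop-2-ynoate | COc1ccc(-c2cc(=O)c3c(OC)cc(OC)c(-c4cc(OC)ccc4C#CC(=O)[O-])c3o2)cc1.[Cs+] | intermediate
7 | 3-{2-[5,7-dimethoxy-2-(4-methoxyphenyl)-4-oxo-4H-chromen-8-yl]-4-methoxyphenyl}prop-2-ynoic acid | COc1ccc(-c2cc(=O)c3c(OC)cc(OC)c(-c4cc(OC)ccc4C#CC(=O)O)c3o2)cc1 | intermediate
8 | 3,5-bis(benzyloxy)phenol | Oc1cc(OCc2ccccc2)cc(OCc2ccccc2)c1 | starting material
9 | 3,5-bis(benzyloxy)phenyl N-isopropylcarbamate | CC(C)NC(=O)Oc1cc(OCc2ccccc2)cc(OCc2ccccc2)c1 | intermediate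
10 | 3,5-bis(benzyloxy)phenyl N-(tert-butyldimethylsilyl)-N-isopropylcarbamate | CC(C)N([Si](C)(C)C(C)(C)C)C(=O)Oc1cc(OCc2ccccc2)cc(OCc2ccccc2)c1 | intermediate
11 | [2,4-bis(benzyloxy)-6-{[(tert-butyldimethylsilyl)(isopropyl)carbamoyl]oxy}phenyl]lithium | [Li]c1c(OC(=O)N(C(C)C)[Si](C)(C)C(C)(C)C)cc(OCc2ccccc2)cc1OCc1ccccc1 | intermediate
12 | 3,5-bis(benzyloxy)-2-(trimethylsilyl)phenyl N-(tert-butyldimethylsilyl)-N-isopropylcarbamate | CC(C)N([Si](C)(C)C(C)(C)C)C(=O)Oc1cc(OCc2ccccc2)cc(OCc2ccccc2)c1[Si](C)(C)C | intermediate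
13 | 3,5-bis(benzyloxy)-2-(trimethylsilyl)phenyl N-isopropylcarbamate | CC(C)NC(=O)Oc1cc(OCc2ccccc2)cc(OCc2ccccc2)c1[Si](C)(C)C | intermediate
14 | 3,5-bis(benzyloxy)-2-(trimethylsilyl)phenol | Oc1cc(OCc2ccccc2)cc(OCc2ccccc2)c1[Si](C)(C)C | intermediate
15 | 3,5-bis(benzyloxy)-2-(trimethylsilyl)phenyl trifluoromethanesulfonate | FC(F)(F)S(=O)(=O)Oc1cc(OCc2ccccc2)cc(OCc2ccccc2)c1[Si](C)(C)C | intermediate
16 | 3,5-bis(benzyloxy)benzyne (1,2-didehydro-3,5-bis(benzyloxy)benzene) | O(Cc1ccccc1)C1=CC(OCc2ccccc2)=CC#C1 | intermediate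
17 | cesium 3,5-bis(benzyloxy)-2-(3-{2-[5,7-dimethoxy-2-(4-methoxyphenyl)-4-oxo-4H-chromen-8-yl]-4-methoxyphenyl}prop-2-ynoyl)phenolate | COc1ccc(-c2cc(=O)c3c(OC)cc(OC)c(-c4cc(OC)ccc4C#CC(=O)c4c([O-])cc(OCc5ccccc5)cc4OCc4ccccc4)c3o2)cc1.[Cs+] | intermediate
18 | 5,7-bis(benzyloxy)-2-{2-[5,7-dimethoxy-2-(4-methoxyphenyl)-4-oxo-4H-chromen-8-yl]-4-methoxyphenyl}-4H-chromen-4-one | COc1ccc(-c2cc(=O)c3c(OC)cc(OC)c(-c4cc(OC)ccc4-c4cc(=O)c5c(OCc6ccccc6)cc(OCc6ccccc6)cc5o4)c3o2)cc1 | intermediate
19 | 5,7-bis[(dichloroboranyl)oxy]-2-{2-[5-[(dichloroboranyl)oxy]-7-methoxy-2-(4-methoxyphenyl)-4-oxo-4H-chromen-8-yl]-4-methoxyphenyl}-4H-chromen-4-one | COc1ccc(-c2cc(=O)c3c(OB(Cl)Cl)cc(OC)c(-c4cc(OC)ccc4-c4cc(=O)c5c(OB(Cl)Cl)cc(OB(Cl)Cl)cc5o4)c3o2)cc1 | intermediate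
20 | 5,7-dihydroxy-2-{2-[5-hydroxy-7-methoxy-2-(4-methoxyphenyl)-4-oxo-4H-chromen-8-yl]-4-methoxyphenyl}-4H-chromen-4-one | COc1ccc(-c2cc(=O)c3c(O)cc(OC)c(-c4cc(OC)ccc4-c4cc(=O)c5c(O)cc(O)cc5o4)c3o2)cc1 | target

## Step count and risk

Total steps: 9. Longest linear sequence: 6 (steps 1, 2, 3, 4, 8, 9 from compound 1); the aryne branch (steps 5, 6, 7) joins at step 8.

Step 8 (key step). Three processes could divert it:
- protonation of the aryl anion before the acyl shift, which would stop at the aryl ester;
- 5-exo closure of the ynone phenoxide to the aurone skeleton in place of 6-endo closure;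
- thermal decarboxylation of the propiolate at 125 °C before it meets the aryne.

The fallback closes ring C1 at O1–C2 by known chemistry. It sets out from aldehyde 4 and comes back at 18. Pinnick oxidation (NaClO2, NaH2PO4, 2-methyl-2-butene, t-BuOH/H2O) should give 2-[5,7-dimethoxy-2-(4-methoxyphenyl)-4-oxo-4H-chromen-8-yl]-4-methoxybenzoic acid F1. Steglich esterification (EDC·HCl, DMAP, CH2Cl2) with commercial 1-[2,4-bis(benzyloxy)-6-hydroxyphenyl]ethanone should give the aryl ester F2. Baker–Venkataraman rearrangement (LiHMDS, THF, −20 °C to rt) should give the 1,3-diketone F3, and cyclodehydration (TsOH, toluene, 80 °C) should give 18.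

Step 2. Protodeboronation of the ortho-formyl boronic acid could outrun the slow oxidative addition and transmetalation at the di-ortho-substituted iodide. The fallback inverts the polarity. It sets out from iodide 2 and comes back at 4. Miyaura borylation (B2pin2, PdCl2(dppf), KOAc, dioxane, 90 °C) should give the 8-boronate F4, 5,7-dimethoxy-2-(4-methoxyphenyl)-8-(4,4,5,5-tetramethyl-1,3,2-dioxaborolan-2-yl)-4H-chromen-4-one. F4 is then coupled with commercial 2-bromo-4-methoxybenzaldehyde (Pd(OAc)2, SPhos, K3PO4, toluene/H2O) to give 4.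

Step 4. Carboxylation is reversible, so incomplete conversion or loss of CO2 during acidification and isolation is the likely failure. Silver-induced attack of the neighbouring C7'' methoxy oxygen on the alkyne is a lesser concern. The fallback brings in the carboxyl carbon as carbon monoxide. It sets out from alkyne 5 and comes back at 7. Oxidative methoxycarbonylation (PdCl2 cat., CuCl2, NaOAc, CO 1 atm, MeOH, rt) should give the methyl ester F5, methyl 3-{2-[5,7-dimethoxy-2-(4-methoxyphenyl)-4-oxo-4H-chromen-8-yl]-4-methoxyphenyl}prop-2-ynoate. Saponification (LiOH, THF/H2O, 0 °C) then gives 7.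

Step 9. Benzyl cations could alkylate the electron-rich rings A1 and A2 if scavenging is slow, and over-long exposure could begin to cleave the C7'' methyl ether. The fallback separates the two deprotections. It sets out from 18 and comes back at 20. Hydrogenolysis (H2, Pd/C, EtOAc/MeOH, rt) should give the diol F6, 5,7-dihydroxy-2-{2-[5,7-dimethoxy-2-(4-methoxyphenyl)-4-oxo-4H-chromen-8-yl]-4-methoxyphenyl}-4H-chromen-4-one. Chelation-controlled peri demethylation (AlCl3, MeCN, 60 °C) then gives 20.

## Further compounds

F1 | step 8 | 2-[5,7-dimethoxy-2-(4-methoxyphenyl)-4-oxo-4H-chromen-8-yl]-4-methoxybenzoic acid | COc1ccc(-c2cc(=O)c3c(OC)cc(OC)c(-c4cc(OC)ccc4C(=O)O)c3o2)cc1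
F2 | step 8 | 2-acetyl-3,5-bis(benzyloxy)phenyl 2-[5,7-dimethoxy-2-(4-methoxyphenyl)-4-oxo-4H-chromen-8-yl]-4-methoxybenzoate | COc1ccc(-c2cc(=O)c3c(OC)cc(OC)c(-c4cc(OC)ccc4C(=O)Oc4cc(OCc5ccccc5)cc(OCc5ccccc5)c4C(C)=O)c3o2)cc1
F3 | step 8 | 1-[2,4-bis(benzyloxy)-6-hydroxyphenyl]-3-{2-[5,7-dimethoxy-2-(4-methoxyphenyl)-4-oxo-4H-chromen-8-yl]-4-methoxyphenyl}propane-1,3-dione | COc1ccc(-c2cc(=O)c3c(OC)cc(OC)c(-c4cc(OC)ccc4C(=O)CC(=O)c4c(O)cc(OCc5ccccc5)cc4OCc4ccccc4)c3o2)cc1
F4 | step 2 | 5,7-dimethoxy-2-(4-methoxyphenyl)-8-(4,4,5,5-tetramethyl-1,3,2-dioxaborolan-2-yl)-4H-chromen-4-one | COc1ccc(-c2cc(=O)c3c(OC)cc(OC)c(B4OC(C)(C)C(C)(C)O4)c3o2)cc1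
F5 | step 4 | methyl 3-{2-[5,7-dimethoxy-2-(4-methoxyphenyl)-4-oxo-4H-chromen-8-yl]-4-methoxyphenyl}prop-2-ynoate | COC(=O)C#Cc1ccc(OC)cc1-c1c(OC)cc(OC)c2c(=O)cc(-c3ccc(OC)cc3)oc12
F6 | step 9 | 5,7-dihydroxy-2-{2-[5,7-dimethoxy-2-(4-methoxyphenyl)-4-oxo-4H-chromen-8-yl]-4-methoxyphenyl}-4H-chromen-4-one | COc1ccc(-c2cc(=O)c3c(OC)cc(OC)c(-c4cc(OC)ccc4-c4cc(=O)c5c(O)cc(O)cc5o4)c3o2)cc1
A1 | alternative 1 | 5,7-bis(benzyloxy)-2-(2-bromo-4-methoxyphenyl)-4H-chromen-4-one | COc1ccc(-c2cc(=O)c3c(OCc4ccccc4)cc(OCc4ccccc4)cc3o2)c(Br)c1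
A2 | alternative 1 | 5,7-bis(benzyloxy)-2-[4-methoxy-2-(4,4,5,5-tetramethyl-1,3,2-dioxaborolan-2-yl)phenyl]-4H-chromen-4-one | COc1ccc(-c2cc(=O)c3c(OCc4ccccc4)cc(OCc4ccccc4)cc3o2)c(B2OC(C)(C)C(C)(C)O2)c1
A3 | alternative 2 | methyl 6-[5-methoxy-2-(methoxycarbonyl)phenyl]-3,5-dioxohexanoate | COC(=O)CC(=O)CC(=O)Cc1cc(OC)ccc1C(=O)OC
A4 | alternative 2 | methyl 4-methoxy-2-(2,4,6-trihydroxyphenyl)benzoate | COC(=O)c1ccc(OC)cc1-c1c(O)cc(O)cc1O
A5 | alternative 2 | 1,3-dihydroxy-9-methoxy-6H-benzo[c]chromen-6-one | COc1ccc2c(c1)-c1c(O)cc(O)cc1OC2=O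
A6 | alternative 3 | 5,7-bis(benzyloxy)-2-{[5,7-dimethoxy-2-(4-methoxyphenyl)-4-oxo-4H-chromen-8-yl]ethynyl}-4H-chromen-4-one | O=c1cc(C#Cc2c(OC)cc(OC)c3c(=O)cc(-c4ccc(OC)cc4)oc23)oc2cc(OCc3ccccc3)cc(OCc3ccccc3)c12
A7 | alternative 3 | 2-methoxybuta-1,3-diene | COC(=C)C=C
A8 | alternative 3 | 5,7-bis(benzyloxy)-2-{2-[5,7-dimethoxy-2-(4-methoxyphenyl)-4-oxo-4H-chromen-8-yl]-4-methoxycyclohexa-1,4-dien-1-yl}-4H-chromen-4-one | COC1=CCC(-c2cc(=O)c3c(OCc4ccccc4)cc(OCc4ccccc4)cc3o2)=C(-c2c(OC)cc(OC)c3c(=O)cc(-c4ccc(OC)cc4)oc23)C1
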